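Both halves of the target are the same unit: a 2,2-dimethyloxepane (O1, C2–C7) trans-fused along C6–C7 to a cyclohexane (C6–C11), joined tail to tail through C12–C12'. This is the oxidation pattern of a squalene end epoxidised at C2–C3 and C6–C7, so the plan disconnects O1–C2 and C6–C11 in both halves at once. One Lewis-acid-triggered cascade on an acyclic (3S,6S,7S,3'S,6'S,7'S)-tetraepoxide carrying two (Z)-allylsilanes (CH2SiMe3 on C10 and C10') should close all four rings and set C6 and C11 in each half, leaving two C10 methylenes that are then differentiated into the cis- and trans-acetoxy centres.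

Key step: step 10

Locants (each half, primes for the second): C2 = CMe2–O, C3 = carbonyl carbon, C6 = ring-fusion C–CH3, C7 = ring-fusion CH–O, C10 = C(CH3)OAc, C11 = CH bearing the bridge, C12 = bridge CH2.

Stereochemical bookkeeping: the target is 6S,7S,11S in both halves, 10R (acetate axial, cis to C12) in one and 10'S (acetate equatorial, trans to C12') in the other. The ring centres are therefore C2-symmetric and require S-configured epoxides and a (Z)-allylsilane (CH2SiMe3 cis to C12).

Assumption: the L-fructose-derived Shi ketone needed for the S-epoxides is taken as purchasable (it is otherwise prepared from L-sorbose).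

Step 1
Reactants: 1 methyl acetoacetate; 2 geranyl bromide
Product: 3 methyl (6E)-7,11-dimethyl-3-oxododeca-6,10-dienoate
Conditions: NaH, THF, 0 °C; n-BuLi, 0 °C; then 2, 0 °C to 23 °C
Reagents that add atoms: none
Why: The acetoacetate dianion alkylates only at its more nucleophilic terminal carbon, and SN2 attack on the primary allylic bromide leaves the E alkene untouched (dianion γ-alkylation).

Step 2
Reactants: 3 methyl (6E)-7,11-dimethyl-3-oxododeca-6,10-dienoate
Product: 4 methyl (2Z,6E)-3-[(diethoxyphosphoryl)oxy]-7,11-dimethyldodeca-2,6,10-trienoate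
Conditions: NaH, Et2O, 0 °C; ClP(O)(OEt)2
Reagents that add atoms: diethyl chlorophosphate, CCOP(=O)(Cl)OCC
Why: The sodium enolate formed in ether is chelated between the two carbonyl oxygens, so O-phosphorylation should give the Z enol phosphate (phosphate cis to the ester), which fixes the later alkene geometry.

Step 3
Reactants: 4 methyl (2Z,6E)-3-[(diethoxyphosphoryl)oxy]-7,11-dimethyldodeca-2,6,10-trienoate; 5 (trimethylsilyl)methylmagnesium chloride
Product: 6 methyl (2Z,6E)-7,11-dimethyl-3-[(trimethylsilyl)methyl]dodeca-2,6,10-trienoate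
Conditions: Ni(acac)2 (cat.), THF, 0 °C to 23 °C
Reagents that add atoms: (trimethylsilyl)methylmagnesium chloride (5), C[Si](C)(C)C[Mg]Cl
Why: Nickel-catalysed Kumada coupling at the enol phosphate C–O bond proceeds with retention of alkene geometry, placing CH2SiMe3 cis to the ester carbon (the future C12), and the hindered Grignard reagent does not add to the ester.

Step 4
Reactants: 6 methyl (2Z,6E)-7,11-dimethyl-3-[(trimethylsilyl)methyl]dodeca-2,6,10-trienoate
Product: 7 methyl (2Z)-5-[(2S,3S)-3-{2-[(2S)-3,3-dimethyloxiran-2-yl]ethyl}-3-methyloxiran-2-yl]-3-[(trimethylsilyl)methyl]pent-2-enoate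
Conditions: 1,2:4,5-di-O-isopropylidene-β-L-erythro-2,3-hexodiulo-2,6-pyranose (cat.), Oxone (2KHSO5·KHSO4·K2SO4), K2CO3, Bu4NHSO4, MeCN/CH2(OMe)2, aq. Na2B4O7 buffer, 0 °C
Reagents that add atoms: potassium peroxymonosulfate (active part of Oxone), [K+].[O-]S(=O)(=O)OO
Why: In this Shi epoxidation the chiral dioxirane oxidises the two electron-rich trisubstituted alkenes through a spiro transition state that, with the L-series ketone, should set C3, C6 and C7 all S, while the ester-conjugated alkene is too electron-poor to react.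

Step 5
Reactants: 7 methyl (2Z)-5-[(2S,3S)-3-{2-[(2S)-3,3-dimethyloxiran-2-yl]ethyl}-3-methyloxiran-2-yl]-3-[(trimethylsilyl)methyl]pent-2-enoate
Product: 8 (2Z)-5-[(2S,3S)-3-{2-[(2S)-3,3-dimethyloxiran-2-yl]ethyl}-3-methyloxiran-2-yl]-3-[(trimethylsilyl)methyl]pent-2-en-1-ol
Conditions: i-Bu2AlH, CH2Cl2, −78 °C; aq. Rochelle salt
Reagents that add atoms: none
Why: The aluminium hydride reduces the conjugated ester in 1,2-fashion to the allylic alcohol at −78 °C, where trisubstituted epoxides and the allylsilane are inert.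

Step 6
Reactants: 8 (2Z)-5-[(2S,3S)-3-{2-[(2S)-3,3-dimethyloxiran-2-yl]ethyl}-3-methyloxiran-2-yl]-3-[(trimethylsilyl)methyl]pent-2-en-1-ol
Product: 10 (2Z)-1-bromo-5-[(2S,3S)-3-{2-[(2S)-3,3-dimethyloxiran-2-yl]ethyl}-3-methyloxiran-2-yl]-3-[(trimethylsilyl)methyl]pent-2-ene, via allylic mesylate 9 (not isolated)
Conditions: MsCl, Et3N, THF, −45 °C; then LiBr, THF, −45 °C to 0 °C; used at once
Reagents that add atoms: lithium bromide, [Li+].[Br-]
Why: Mesylation followed by SN2 displacement with bromide at low temperature should convert the primary allylic alcohol into the bromide without allylic transposition, epoxide opening or loss of silicon.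

Step 7
Reactants: 10 (2Z)-1-bromo-5-[(2S,3S)-3-{2-[(2S)-3,3-dimethyloxiran-2-yl]ethyl}-3-methyloxiran-2-yl]-3-[(trimethylsilyl)methyl]pent-2-ene (one half of the material)
Product: 11 {[(2Z)-5-[(2S,3S)-3-{2-[(2S)-3,3-dimethyloxiran-2-yl]ethyl}-3-methyloxiran-2-yl]-3-[(trimethylsilyl)methyl]pent-2-en-1-yl]sulfonyl}benzene
Conditions: PhSO2Na, DMF, 0 °C to 23 °C
Reagents that add atoms: sodium benzenesulfinate, [Na+].[O-]S(=O)c1ccccc1
Why: The soft sulfinate anion S-alkylates the primary allylic bromide (SN2) to give the allylic sulfone that serves as the nucleophilic half of the tail-to-tail union.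

Step 8
Reactants: 11 {[(2Z)-5-[(2S,3S)-3-{2-[(2S)-3,3-dimethyloxiran-2-yl]ethyl}-3-methyloxiran-2-yl]-3-[(trimethylsilyl)methyl]pent-2-en-1-yl]sulfonyl}benzene; 10 (2Z)-1-bromo-5-[(2S,3S)-3-{2-[(2S)-3,3-dimethyloxiran-2-yl]ethyl}-3-methyloxiran-2-yl]-3-[(trimethylsilyl)methyl]pent-2-ene
Product: 12 (3S,6S,7S,10Z,14Z,18S,19S,22S)-2,3:6,7:18,19:22,23-tetraepoxy-2,6,19,23-tetramethyl-12-(phenylsulfonyl)-10,15-bis[(trimethylsilyl)methyl]tetracosa-10,14-diene (both C12 epimers)
Conditions: n-BuLi, THF, −78 °C; then 10, −78 °C to −20 °C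
Reagents that add atoms: none
Why: The sulfone-stabilised allylic carbanion alkylates at its α-carbon with the primary allylic bromide (SN2), forging C12–C12'; attack on its own epoxide is geometrically impossible across the trans chain, and the new sulfone-bearing stereocentre is erased in the next step.

Step 9
Reactants: 12 (3S,6S,7S,10Z,14Z,18S,19S,22S)-2,3:6,7:18,19:22,23-tetraepoxy-2,6,19,23-tetramethyl-12-(phenylsulfonyl)-10,15-bis[(trimethylsilyl)methyl]tetracosa-10,14-diene
Product: 13 (3S,6S,7S,10Z,14Z,18S,19S,22S)-2,3:6,7:18,19:22,23-tetraepoxy-2,6,19,23-tetramethyl-10,15-bis[(trimethylsilyl)methyl]tetracosa-10,14-diene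
Conditions: Na/Hg (5%), Na2HPO4, MeOH/THF, −20 °C
Reagents that add atoms: none
Why: Buffered sodium amalgam cleaves the allylic C–S bond by electron transfer and should protonate the less substituted C12 terminus, under conditions that epoxides and allylsilanes tolerate (reductive desulfonylation).

Step 10
Reactants: 13 (3S,6S,7S,10Z,14Z,18S,19S,22S)-2,3:6,7:18,19:22,23-tetraepoxy-2,6,19,23-tetramethyl-10,15-bis[(trimethylsilyl)methyl]tetracosa-10,14-diene
Product: 15 6,6'-(ethane-1,2-diyl)bis[(3S,5aS,6R,9aS)-2,2,5a-trimethyl-7-methylidenedecahydro-1-benzoxepin-3-ol], via bis(trimethylsilyl) ether 14 (not isolated)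
Conditions: Me3SiOTf, 2,6-di-tert-butyl-4-methylpyridine, CH2Cl2, −78 °C; then K2CO3, MeOH, 23 °C
Reagents that add atoms: none
Why: O-Silylation of each terminal epoxide lets the tertiary C2–O bond ionise, the neighbouring 6,7-epoxide oxygen captures C2 to give a bicyclic epoxonium ion, and the allylsilane carbon C11 opens this ion at tertiary C6 with loss of Me3Si+ (returned as the silyl triflate), leaving a C3 silyl ether that is methanolysed to the diol. The closest known reaction is the silyl-triflate-promoted tandem oxa- and carbacyclisation of a 1,5-diepoxide with an allylsilane terminator, run here at two remote and independent chain ends. Each oxepane closes by endo attack of the epoxide oxygen at C2 (seven-membered after C6–O scission) and each cyclohexane by 6-endo SE2' attack of the alkene on C6. C7 keeps its C–O bond and so its configuration, C6 is inverted because C11 enters anti to the departing oxygen, C11 is set by a chair transition state in which the Z allylsilane (C9 trans to C12) places C12 equatorial and cis to the C6 methyl, and C3 is retained. The step needs activation of the terminal over the internal epoxides and tertiary-selective opening at C2 and C6, which the methyl substitution pattern secures, while the hindered pyridine removes adventitious acid and the CH2CH2 spacer keeps the two cascades apart.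

Step 11
Reactants: 15 6,6'-(ethane-1,2-diyl)bis[(3S,5aS,6R,9aS)-2,2,5a-trimethyl-7-methylidenedecahydro-1-benzoxepin-3-ol]
Product: 16 mono-epoxide of 15 in which C10'=CH2 has become a (10'S)-spiro-oxirane (oxygen equatorial and trans to C12'; epoxide CH2 axial)
Conditions: mCPBA (0.9 equiv), NaHCO3, CH2Cl2, 0 °C; recovered 15 resubmitted
Reagents that add atoms: 3-chloroperbenzoic acid, OOC(=O)c1cccc(Cl)c1
Why: Sub-stoichiometric Prilezhaev epoxidation should functionalise one of the two equivalent remote methylenes, which by C2 symmetry gives one mono-epoxide, and the peracid should approach the face opposite the axial C6' methyl so that the oxygen becomes equatorial.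

Step 12
Reactants: 16 mono-epoxide of 15 with a (10'S)-spiro-oxirane
Product: 17 triol in which the second half carries (10'S)-C(CH3)OH (hydroxyl equatorial and trans to C12'; methyl axial) while the first half keeps C10=CH2
Conditions: LiAlH4, THF, 0 °C to reflux
Reagents that add atoms: none
Why: Hydride opens the 1,1-disubstituted epoxide at its unhindered CH2 terminus (SN2), turning that carbon into the axial C10' methyl and leaving the equatorial tertiary C–O bond untouched.

Step 13
Reactants: 17 triol with (10'S)-C(CH3)OH and C10=CH2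
Product: 19 keto triol in which C10=CH2 of 17 is replaced by C10=O, via spiro-1,2,4-trioxolane 18 (not isolated)
Conditions: O3, CH2Cl2, −78 °C; then PPh3, −78 °C to 23 °C
Reagents that add atoms: ozone, [O-][O+]=O
Why: Ozonolysis with reductive work-up cleaves the remaining 1,1-disubstituted alkene to the C10 ketone, alcohols and ethers being inert at −78 °C and C11 already holding its substituent in the stable equatorial position.

Step 14
Reactants: 19 keto triol with C10=O
Product: 20 tetraol with (10R)-C(CH3)OH in the first half (hydroxyl axial and cis to C12) and (10'S)-C(CH3)OH in the second (hydroxyl equatorial); C3 and C3' carbinols free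
Conditions: MeMgBr, CeCl3, THF, −78 °C to 0 °C
Reagents that add atoms: methylmagnesium bromide, C[Mg]Br
Why: The organocerium reagent should add to the hindered, enolisable ketone without deprotonation and from the equatorial direction, because the axial face is blocked by the 1,3-diaxial C6 methyl, giving the equatorial methyl and axial hydroxyl, the C10 epimer of the other half.

Step 15
Reactants: 20 tetraol
Product: 21 diketone diol (6S,7S,10R,11S,6'S,7'S,10'S,11'S) with C3 and C3' as ketones and both tertiary C10 carbinols free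
Conditions: Dess–Martin periodinane, NaHCO3, CH2Cl2, 23 °C
Reagents that add atoms: none
Why: Dess–Martin oxidation converts the two secondary C3 carbinols into ketones while the tertiary alcohols cannot be oxidised, and no stereocentre is adjacent to the new carbonyl groups.

Step 16
Reactants: 21 diketone diol
Product: 22 (5aS,6S,7R,9aS)-6-{2-[(5aS,6S,7S,9aS)-7-acetoxy-2,2,5a,7-tetramethyl-3-oxodecahydro-1-benzoxepin-6-yl]ethyl}-2,2,5a,7-tetramethyl-3-oxodecahydro-1-benzoxepin-7-yl acetate (CNP0325605.1)
Conditions: Ac2O, DMAP, Et3N, CH2Cl2, 40 °C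
Reagents that add atoms: acetic anhydride, CC(=O)OC(C)=O
Why: DMAP-catalysed acylation (nucleophilic catalysis) should acetylate both tertiary alcohols under basic, non-ionising conditions that leave the ketones and the C10 configurations untouched.

Compound list
1 | methyl acetoacetate | COC(=O)CC(C)=O | starting material
2 | geranyl bromide, (2E)-1-bromo-3,7-dimethylocta-2,6-diene | CC(C)=CCC/C(C)=C/CBr | starting material
3 | methyl (6E)-7,11-dimethyl-3-oxododeca-6,10-dienoate | CC(C)=CCC/C(C)=C/CCC(=O)CC(=O)OC | intermediate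
4 | methyl (2Z,6E)-3-[(diethoxyphosphoryl)oxy]-7,11-dimethyldodeca-2,6,10-trienoate | COC(=O)/C=C(OP(=O)(OCC)OCC)/CC/C=C(C)/CCC=C(C)C | intermediate
5 | (trimethylsilyl)methylmagnesium chloride | C[Si](C)(C)C[Mg]Cl | starting material
6 | methyl (2Z,6E)-7,11-dimethyl-3-[(trimethylsilyl)methyl]dodeca-2,6,10-trienoate | COC(=O)/C=C(C[Si](C)(C)C)/CC/C=C(C)/CCC=C(C)C | intermediate
7 | methyl (2Z)-5-[(2S,3S)-3-{2-[(2S)-3,3-dimethyloxiran-2-yl]ethyl}-3-methyloxiran-2-yl]-3-[(trimethylsilyl)methyl]pent-2-enoate | COC(=O)/C=C(C[Si](C)(C)C)/CC[C@@H]1O[C@@]1(C)CC[C@@H]1OC1(C)C | intermediate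
8 | (2Z)-5-[(2S,3S)-3-{2-[(2S)-3,3-dimethyloxiran-2-yl]ethyl}-3-methyloxiran-2-yl]-3-[(trimethylsilyl)methyl]pent-2-en-1-ol | OC/C=C(C[Si](C)(C)C)/CC[C@@H]1O[C@@]1(C)CC[C@@H]1OC1(C)C | intermediate
9 | methanesulfonate of 8 (formed in the flask) | CS(=O)(=O)OC/C=C(C[Si](C)(C)C)/CC[C@@H]1O[C@@]1(C)CC[C@@H]1OC1(C)C | intermediate
10 | (2Z)-1-bromo-5-[(2S,3S)-3-{2-[(2S)-3,3-dimethyloxiran-2-yl]ethyl}-3-methyloxiran-2-yl]-3-[(trimethylsilyl)methyl]pent-2-ene | BrC/C=C(C[Si](C)(C)C)/CC[C@@H]1O[C@@]1(C)CC[C@@H]1OC1(C)C | intermediate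
11 | {[(2Z)-5-[(2S,3S)-3-{2-[(2S)-3,3-dimethyloxiran-2-yl]ethyl}-3-methyloxiran-2-yl]-3-[(trimethylsilyl)methyl]pent-2-en-1-yl]sulfonyl}benzene | O=S(=O)(c1ccccc1)C/C=C(C[Si](C)(C)C)/CC[C@@H]1O[C@@]1(C)CC[C@@H]1OC1(C)C | intermediate
12 | (3S,6S,7S,10Z,14Z,18S,19S,22S)-2,3:6,7:18,19:22,23-tetraepoxy-2,6,19,23-tetramethyl-12-(phenylsulfonyl)-10,15-bis[(trimethylsilyl)methyl]tetracosa-10,14-diene, both C12 epimers | CC1(C)O[C@H]1CC[C@]1(C)O[C@H]1CC/C(C[Si](C)(C)C)=C/C(S(=O)(=O)c1ccccc1)C/C=C(C[Si](C)(C)C)/CC[C@@H]1O[C@@]1(C)CC[C@@H]1OC1(C)C | intermediate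
13 | (3S,6S,7S,10Z,14Z,18S,19S,22S)-2,3:6,7:18,19:22,23-tetraepoxy-2,6,19,23-tetramethyl-10,15-bis[(trimethylsilyl)methyl]tetracosa-10,14-diene (key-step precursor) | CC1(C)O[C@H]1CC[C@]1(C)O[C@H]1CC/C(C[Si](C)(C)C)=C/CC/C=C(C[Si](C)(C)C)/CC[C@@H]1O[C@@]1(C)CC[C@@H]1OC1(C)C | intermediate
14 | 6,6'-(ethane-1,2-diyl)bis[(3S,5aS,6R,9aS)-2,2,5a-trimethyl-7-methylidene-3-[(trimethylsilyl)oxy]decahydro-1-benzoxepine] (formed in the flask) | C=C1CC[C@@H]2OC(C)(C)[C@@H](O[Si](C)(C)C)CC[C@@]2(C)[C@@H]1CC[C@H]1[C@]2(C)CC[C@H](O[Si](C)(C)C)C(C)(C)O[C@H]2CCC1=C | intermediate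
15 | 6,6'-(ethane-1,2-diyl)bis[(3S,5aS,6R,9aS)-2,2,5a-trimethyl-7-methylidenedecahydro-1-benzoxepin-3-ol] (key-step product) | C=C1CC[C@@H]2OC(C)(C)[C@@H](O)CC[C@@]2(C)[C@@H]1CC[C@H]1[C@]2(C)CC[C@H](O)C(C)(C)O[C@H]2CCC1=C | intermediate
16 | mono-epoxide of 15: (10'S)-spiro-oxirane at C10' (O equatorial, trans to C12'; CH2 axial), other half unchanged | C=C1CC[C@@H]2OC(C)(C)[C@@H](O)CC[C@@]2(C)[C@@H]1CC[C@H]1[C@]2(C)CC[C@H](O)C(C)(C)O[C@H]2CC[C@@]13CO3 | intermediate
17 | triol: (10'S)-C(CH3)OH (OH equatorial, CH3 axial) in one half, C10=CH2 in the other, C3 and C3' carbinols S | C=C1CC[C@@H]2OC(C)(C)[C@@H](O)CC[C@@]2(C)[C@@H]1CC[C@H]1[C@]2(C)CC[C@H](O)C(C)(C)O[C@H]2CC[C@]1(C)O | intermediate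
18 | spiro-1,2,4-trioxolane (ozonide) of 17 at C10, either configuration at the spiro carbon (formed in the flask) | C1OOC2(O1)CC[C@@H]3OC(C)(C)[C@@H](O)CC[C@@]3(C)[C@@H]2CC[C@H]1[C@]2(C)CC[C@H](O)C(C)(C)O[C@H]2CC[C@]1(C)O | intermediate
19 | keto triol: C10 ketone in one half, (10'S)-C(CH3)OH in the other | O=C1CC[C@@H]2OC(C)(C)[C@@H](O)CC[C@@]2(C)[C@@H]1CC[C@H]1[C@]2(C)CC[C@H](O)C(C)(C)O[C@H]2CC[C@]1(C)O | intermediate
20 | tetraol (3S,6S,7S,10R,11S,3'S,6'S,7'S,10'S,11'S): axial C10 OH cis to C12, equatorial C10' OH trans to C12' | O[C@]1(C)CC[C@@H]2OC(C)(C)[C@@H](O)CC[C@@]2(C)[C@@H]1CC[C@H]1[C@]2(C)CC[C@H](O)C(C)(C)O[C@H]2CC[C@]1(C)O | intermediate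
21 | diketone diol (6S,7S,10R,11S,6'S,7'S,10'S,11'S): C3 and C3' ketones, both tertiary C10 carbinols free | O[C@]1(C)CC[C@@H]2OC(C)(C)C(=O)CC[C@@]2(C)[C@@H]1CC[C@H]1[C@]2(C)CCC(=O)C(C)(C)O[C@H]2CC[C@]1(C)O | intermediate
22 | (5aS,6S,7R,9aS)-6-{2-[(5aS,6S,7S,9aS)-7-acetoxy-2,2,5a,7-tetramethyl-3-oxodecahydro-1-benzoxepin-6-yl]ethyl}-2,2,5a,7-tetramethyl-3-oxodecahydro-1-benzoxepin-7-yl acetate (CNP0325605.1) | CC(=O)O[C@]1(C)CC[C@@H]2OC(C)(C)C(=O)CC[C@@]2(C)[C@@H]1CC[C@H]1[C@]2(C)CCC(=O)C(C)(C)O[C@H]2CC[C@]1(C)OC(C)=O | target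

Total step count: 16. Longest linear sequence: 16 steps (steps 1 to 16; the sulfone of step 7 is made from the bromide of step 6 and rejoined with it in step 8).

Steps most likely to fail

Step 10. Both cascades must run to completion on one chain. Activation of an internal instead of a terminal epoxide, capture or elimination of the C2 cation before the epoxide oxygen arrives, or proto-desilylation before ring closure at either end would each divert material, and the losses of a single cascade are compounded. The fallback closes the rings one half at a time and makes the C12–C12' bond afterwards. It sets out from alcohol 8. Silylation (t-BuPh2SiCl, imidazole, DMF) gives the tert-butyldiphenylsilyl ether of 8 F1. The single, precedented cascade (Me3SiOTf, 2,6-di-tert-butyl-4-methylpyridine, CH2Cl2, −78 °C) gives the bicyclic C3 trimethylsilyl ether with a silyloxymethyl group on C11 F2. Bu4NF in THF removes both silyl groups to give the bicyclic diol F3. I2, PPh3 and imidazole convert only the primary hydroxyl into the primary iodide F4. Nickel-catalysed reductive homocoupling of this alkyl iodide (NiCl2(dme), 4,4',4''-tri-tert-butyl-2,2':6',2''-terpyridine, Mn powder, DMF, 40 °C) then forms C12–C12' and comes back to the route at diol 15.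

Step 9. Reductive cleavage of the C12–S bond may run with allylic transposition, with loss of the Z geometry at C10=C11 through the intermediate allyl anion, or with attack on the epoxides. The fallback avoids the sulfone altogether. It sets out from bromide 10: reductive homocoupling with CoCl(PPh3)3 in benzene at 23 °C joins the two primary allylic carbons head to head with retention of alkene geometry and comes back to the route at precursor 13, so that steps 7 and 8 are no longer needed. This fallback makes no new compound (F0).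

Step 16. Acylation of the axial C10 carbinol, which is 1,3-diaxial to the C6 methyl, may stall, and forcing conditions may cause elimination; the ketones rule out alkoxide methods at this stage. The fallback installs the acetates before the ketones exist. It sets out from tetraol 20. n-BuLi (THF, −78 °C) followed by Ac2O acetylates all four lithium alkoxides to the tetraacetate F5. K2CO3 in MeOH at 0 °C should cleave only the two secondary C3 acetates, tertiary acetates being far slower, to give the 10,10'-diacetate 3,3'-diol F6. Dess–Martin oxidation of F6 then comes back to the route at target 22.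

Further compounds
F1 | step 10 | tert-butyl{[(2Z)-5-[(2S,3S)-3-{2-[(2S)-3,3-dimethyloxiran-2-yl]ethyl}-3-methyloxiran-2-yl]-3-[(trimethylsilyl)methyl]pent-2-en-1-yl]oxy}diphenylsilane | CC(C)(C)[Si](c1ccccc1)(c1ccccc1)OC/C=C(C[Si](C)(C)C)/CC[C@@H]1O[C@@]1(C)CC[C@@H]1OC1(C)C
F2 | step 10 | (3S,5aS,6R,9aS)-6-{[(tert-butyldiphenylsilyl)oxy]methyl}-2,2,5a-trimethyl-7-methylidene-3-[(trimethylsilyl)oxy]decahydro-1-benzoxepine | C=C1CC[C@@H]2OC(C)(C)[C@@H](O[Si](C)(C)C)CC[C@@]2(C)[C@@H]1CO[Si](c1ccccc1)(c1ccccc1)C(C)(C)C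
F3 | step 10 | (3S,5aS,6R,9aS)-6-(hydroxymethyl)-2,2,5a-trimethyl-7-methylidenedecahydro-1-benzoxepin-3-ol | C=C1CC[C@@H]2OC(C)(C)[C@@H](O)CC[C@@]2(C)[C@@H]1CO
F4 | step 10 | (3S,5aS,6R,9aS)-6-(iodomethyl)-2,2,5a-trimethyl-7-methylidenedecahydro-1-benzoxepin-3-ol | C=C1CC[C@@H]2OC(C)(C)[C@@H](O)CC[C@@]2(C)[C@@H]1CI
F0 | step 9 | none | none
F5 | step 16 | tetraacetate of tetraol 20 (3,3'-di-O-acetyl and 10,10'-di-O-acetyl) | CC(=O)O[C@]1(C)CC[C@@H]2OC(C)(C)[C@@H](OC(C)=O)CC[C@@]2(C)[C@@H]1CC[C@H]1[C@]2(C)CC[C@H](OC(C)=O)C(C)(C)O[C@H]2CC[C@]1(C)OC(C)=O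
F6 | step 16 | 10,10'-diacetate of tetraol 20 with free 3,3'-carbinols | CC(=O)O[C@]1(C)CC[C@@H]2OC(C)(C)[C@@H](O)CC[C@@]2(C)[C@@H]1CC[C@H]1[C@]2(C)CC[C@H](O)C(C)(C)O[C@H]2CC[C@]1(C)OC(C)=O
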